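**Plan**

- Retrosynthesis: once the helper groups (two O-benzyl, two C–Br) and the 4'-O-methyl group are taken off, the only skeletal cut is the biaryl bond C3'–C8'' between ring B of the flavanone unit and ring A of the flavone unit (unprimed and singly primed locants = flavanone unit, doubly and triply primed = flavone unit). The cut gives two intact natural monomers, (2S)-sakuranetin and genkwanin.
- Enabling feature: C3' is one of two homotopic CH positions ortho to the 4'-oxygen of a para-substituted phenol ring (the oxidizable partner). C8'' is the CH between O1'' and the 7''-oxygen and para to the 5''-oxygen of a phloroglucinol-type ring (the nucleophilic partner). This is the pattern of an oxidative phenol–arene coupling, which is run anodically.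
- Forward order: no ring is built, since both heterocycles are bought complete. Sakuranetin is brominated at C6 and C8 (silences its ring A), genkwanin is benzylated at 5''-O and 4'''-O (steers attack to C8'', masks the second free phenol), and the two are joined. The 4'-OH that served as oxidation handle is then methylated, and one hydrogenolysis removes all four helpers.
- Stereochemistry: the single stereocenter C2 (S) comes from the chiral pool and is never touched. Every step after it is base-free or acetate-buffered, so the flavanone cannot open to the chalcone.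

Key step: step 3

Assumption: the C3'–C8'' axis, flanked only by 4'-OMe, 7''-OMe and the ring oxygen O1'', is taken as freely rotating (the target SMILES defines no axial descriptor), so C2 is the only stereogenic element.

**Route**

Step 1
Reactants: 1 (2S)-sakuranetin, (2S)-5-hydroxy-2-(4-hydroxyphenyl)-7-methoxychroman-4-one
Product: 2 (2S)-6,8-dibromo-5-hydroxy-2-(4-hydroxyphenyl)-7-methoxychroman-4-one
Conditions: NBS (2.05 equiv), DMF, 0 °C to rt, dark
Reagents that add atoms: N-bromosuccinimide, O=C1CCC(=O)N1Br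
Why: Electrophilic aromatic bromination, in which C6 and C8 of ring A are each ortho or para to all three ring oxygens and should react far faster than the positions ortho to the single 4'-OH of ring B, so two equivalents of NBS under neutral conditions should fill both positions without touching ring B or the C2 stereocenter, which stays S.

Step 2
Reactants: 3 genkwanin, 5-hydroxy-2-(4-hydroxyphenyl)-7-methoxy-4H-chromen-4-one
Product: 5 5-(benzyloxy)-2-[4-(benzyloxy)phenyl]-7-methoxy-4H-chromen-4-one, via 4'-O-benzylgenkwanin 4 (not isolated)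
Conditions: BnBr (3 equiv), K2CO3 (4 equiv), Bu4NI (cat.), DMF, 80 °C
Reagents that add atoms: benzyl bromide, BrCc1ccccc1
Why: Williamson etherification, in which the free 4'-OH is benzylated first and the hydrogen-bonded 5-OH follows under forcing conditions (excess halide, iodide catalysis, heat), the achiral flavone tolerating the base.

Step 3
Reactants: 2 (2S)-6,8-dibromo-5-hydroxy-2-(4-hydroxyphenyl)-7-methoxychroman-4-one; 5 5-(benzyloxy)-2-[4-(benzyloxy)phenyl]-7-methoxy-4H-chromen-4-one
Product: 7 (2S)-2-{3-[5-(benzyloxy)-2-(4-(benzyloxy)phenyl)-7-methoxy-4-oxo-4H-chromen-8-yl]-4-hydroxyphenyl}-6,8-dibromo-5-hydroxy-7-methoxychroman-4-one, via dienone tautomer 6 (not isolated)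
Conditions: undivided cell, BDD anode, Pt cathode, constant current 5 mA cm−2 (2.2 F per mol of 2), 5 (3 equiv, excess recovered), Bu3NMe+ MeOSO3− (0.1 M), HFIP–CH2Cl2 (4:1), 25 °C
Reagents that add atoms: none
Why: Proposed new method: at the BDD anode in HFIP the ring B phenol of 2 is the most easily oxidized site (ring A is acyl-deactivated and dibrominated, the aryl ethers of 5 oxidize at higher potential), and its HFIP-solvated phenoxyl radical, with spin at the two homotopic ortho carbons C3'/C5' and the para carbon blocked by C2, is captured by C8 of 5; loss of a second electron and a proton rearomatizes the chromone ring to give dienone 6, which tautomerizes to phenol 7 while the cathode discharges protons as H2. The closest known reaction type is the anodic dehydrogenative phenol–arene cross-coupling on boron-doped diamond in fluorinated alcohols, known for simple alkoxyarenes as nucleophiles but not for a chromone-fused ring or for two flavonoid partners, which is why the step is labelled. No ring is closed and no stereocenter is created; C2 should keep its S configuration because the medium is base-free and ring opening to the chalcone has no path. Site selectivity on 5 follows from C8 being para to the 5-benzyloxy group and ortho to the 7-methoxy group and O1, whereas C6 lies between two alkoxy groups and C3 is a far weaker nucleophile. Cross-coupling over homo-coupling is secured by the threefold excess of 5 and by the bromine atoms at C6 and C8 of 2, which take away the only nucleophilic carbons of the phenol partner, and C–C over C–O bond formation is the normal outcome of phenoxyl capture in HFIP.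

Step 4
Reactants: 7 (2S)-2-{3-[5-(benzyloxy)-2-(4-(benzyloxy)phenyl)-7-methoxy-4-oxo-4H-chromen-8-yl]-4-hydroxyphenyl}-6,8-dibromo-5-hydroxy-7-methoxychroman-4-one
Product: 8 (2S)-2-{3-[5-(benzyloxy)-2-(4-(benzyloxy)phenyl)-7-methoxy-4-oxo-4H-chromen-8-yl]-4-methoxyphenyl}-6,8-dibromo-5-hydroxy-7-methoxychroman-4-one
Conditions: CH2N2 (Et2O solution, 3 equiv), CH2Cl2–MeOH, 0 °C to rt
Reagents that add atoms: diazomethane, C=[N+]=[N-]
Why: O-Methylation of a phenol with diazomethane, in which the free 4'-OH protonates the reagent and is methylated under neutral conditions while the 5-OH, locked in a hydrogen bond to the C4 carbonyl, is the classically unreactive position, and the absence of base keeps the 4'-hydroxyflavanone from opening to the chalcone so that C2 stays S.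

Step 5
Reactants: 8 (2S)-2-{3-[5-(benzyloxy)-2-(4-(benzyloxy)phenyl)-7-methoxy-4-oxo-4H-chromen-8-yl]-4-methoxyphenyl}-6,8-dibromo-5-hydroxy-7-methoxychroman-4-one
Product: 9 (2S)-5-hydroxy-2-{3-[5-hydroxy-2-(4-hydroxyphenyl)-7-methoxy-4-oxo-4H-chromen-8-yl]-4-methoxyphenyl}-7-methoxychroman-4-one
Conditions: H2 (1 atm), 10% Pd/C, NaOAc (2.5 equiv), EtOAc–MeOH (1:1), rt
Reagents that add atoms: none
Why: Catalytic hydrogenolysis, in which Pd/C under H2 should cleave both O-benzyl bonds and both aryl C–Br bonds in one operation, NaOAc takes up the HBr without being basic enough to epimerize C2, and the chromone C2''=C3'' bond and the two ketones are expected to survive at 1 atm and room temperature.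

**Compound list**

1 | (2S)-sakuranetin, (2S)-5-hydroxy-2-(4-hydroxyphenyl)-7-methoxychroman-4-one | COc1cc(O)c2c(c1)O[C@H](c1ccc(O)cc1)CC2=O | starting material
2 | (2S)-6,8-dibromo-5-hydroxy-2-(4-hydroxyphenyl)-7-methoxychroman-4-one | COc1c(Br)c(O)c2c(c1Br)O[C@H](c1ccc(O)cc1)CC2=O | intermediate
3 | genkwanin, 5-hydroxy-2-(4-hydroxyphenyl)-7-methoxy-4H-chromen-4-one | COc1cc(O)c2c(=O)cc(-c3ccc(O)cc3)oc2c1 | starting material
4 | 4'-O-benzylgenkwanin, 2-[4-(benzyloxy)phenyl]-5-hydroxy-7-methoxy-4H-chromen-4-one (not isolated) | COc1cc(O)c2c(=O)cc(-c3ccc(OCc4ccccc4)cc3)oc2c1 | intermediate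
5 | 5-(benzyloxy)-2-[4-(benzyloxy)phenyl]-7-methoxy-4H-chromen-4-one | COc1cc(OCc2ccccc2)c2c(=O)cc(-c3ccc(OCc4ccccc4)cc3)oc2c1 | intermediate
6 | dienone tautomer of 7, (2S)-2-{3-[5-(benzyloxy)-2-(4-(benzyloxy)phenyl)-7-methoxy-4-oxo-4H-chromen-8-yl]-4-oxocyclohexa-1,5-dien-1-yl}-6,8-dibromo-5-hydroxy-7-methoxychroman-4-one, ring carbon C3' undefined (not isolated) | COc1c(Br)c(O)c2c(c1Br)O[C@H](C1=CC(c3c(OC)cc(OCc4ccccc4)c4c(=O)cc(-c5ccc(OCc6ccccc6)cc5)oc34)C(=O)C=C1)CC2=O | intermediate
7 | (2S)-2-{3-[5-(benzyloxy)-2-(4-(benzyloxy)phenyl)-7-methoxy-4-oxo-4H-chromen-8-yl]-4-hydroxyphenyl}-6,8-dibromo-5-hydroxy-7-methoxychroman-4-one | COc1c(Br)c(O)c2c(c1Br)O[C@H](c1ccc(O)c(-c3c(OC)cc(OCc4ccccc4)c4c(=O)cc(-c5ccc(OCc6ccccc6)cc5)oc34)c1)CC2=O | intermediate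
8 | (2S)-2-{3-[5-(benzyloxy)-2-(4-(benzyloxy)phenyl)-7-methoxy-4-oxo-4H-chromen-8-yl]-4-methoxyphenyl}-6,8-dibromo-5-hydroxy-7-methoxychroman-4-one | COc1c(Br)c(O)c2c(c1Br)O[C@H](c1ccc(OC)c(-c3c(OC)cc(OCc4ccccc4)c4c(=O)cc(-c5ccc(OCc6ccccc6)cc5)oc34)c1)CC2=O | intermediate
9 | (2S)-5-hydroxy-2-{3-[5-hydroxy-2-(4-hydroxyphenyl)-7-methoxy-4-oxo-4H-chromen-8-yl]-4-methoxyphenyl}-7-methoxychroman-4-one | COc1cc(O)c2c(c1)O[C@H](c1ccc(OC)c(-c3c(OC)cc(O)c4c(=O)cc(-c5ccc(O)cc5)oc34)c1)CC2=O | target

**Count and risks**

Total step count: 5. Longest linear sequence: 4 steps (steps 1, 3, 4, 5 from compound 1, or steps 2, 3, 4, 5 from compound 3).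

Steps most likely to fail:

1. Step 3 (Proposed new method). The phenoxyl radical of 2 may be consumed by self-coupling, C–O coupling or over-oxidation faster than the weakly nucleophilic chromone ring captures it. The fallback is a Suzuki–Miyaura union of pre-halogenated monomers; it sets out from 2 and 5 and comes back to the route at 8. Compound 2 is O-methylated with diazomethane as in step 4 to give (2S)-6,8-dibromo-5-hydroxy-7-methoxy-2-(4-methoxyphenyl)chroman-4-one F1. Iodination (NIS, catalytic CF3CO2H, MeCN, rt) can only strike ortho to the 4'-methoxy group because ring A is fully substituted, and should give (2S)-6,8-dibromo-5-hydroxy-2-(3-iodo-4-methoxyphenyl)-7-methoxychroman-4-one F2. In parallel 5 is iodinated at C8 under the same conditions to 5-(benzyloxy)-2-[4-(benzyloxy)phenyl]-8-iodo-7-methoxy-4H-chromen-4-one F3. Miyaura borylation (bis(pinacolato)diboron, Pd(dppf)Cl2, KOAc, dioxane, 90 °C) converts this into 5-(benzyloxy)-2-[4-(benzyloxy)phenyl]-7-methoxy-8-(4,4,5,5-tetramethyl-1,3,2-dioxaborolan-2-yl)-4H-chromen-4-one F4. Coupling of F2 and F4 (Pd(OAc)2, SPhos, CsF, dioxane, 70 °C) should deliver 8: the C–I bond reacts before the two doubly flanked C–Br bonds, and the fluoride base is weak enough to spare C2.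

2. Step 5. The chromone C2''=C3'' double bond may be over-reduced, or the benzylic C2–O1 bond opened by hydrogenolysis, while the hindered 5''-O-benzyl group and the flanked bromides are still being removed. The fallback takes the four helpers off by two non-hydrogenative mechanisms; it sets out from 8 and comes back at 9. Lewis-acid debenzylation with a cation scavenger (BCl3, pentamethylbenzene, CH2Cl2, −78 °C, where the unchelated methyl ethers and C2 should be left alone) gives (2S)-6,8-dibromo-5-hydroxy-2-{3-[5-hydroxy-2-(4-hydroxyphenyl)-7-methoxy-4-oxo-4H-chromen-8-yl]-4-methoxyphenyl}-7-methoxychroman-4-one F7. Radical hydrodebromination (Bu3SnH, AIBN, toluene–THF, 80 °C) then gives 9.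

3. Step 4. The 5-OH, made more acidic by the neighbouring bromine at C6, may be methylated in competition, or reaction at the crowded 4'-OH may be slow. The fallback removes the bromines before the methylation; it sets out from 7 and comes back at 9. Radical hydrodebromination (Bu3SnH, AIBN, toluene, 80 °C), which leaves benzyl ethers alone, gives (2S)-2-{3-[5-(benzyloxy)-2-(4-(benzyloxy)phenyl)-7-methoxy-4-oxo-4H-chromen-8-yl]-4-hydroxyphenyl}-5-hydroxy-7-methoxychroman-4-one F5, whose 5-OH is the ordinary chelated hydroxyl of a flavanone. Diazomethane (Et2O, CH2Cl2–MeOH, 0 °C) then gives (2S)-2-{3-[5-(benzyloxy)-2-(4-(benzyloxy)phenyl)-7-methoxy-4-oxo-4H-chromen-8-yl]-4-methoxyphenyl}-5-hydroxy-7-methoxychroman-4-one F6. Hydrogenolysis of the two benzyl ethers alone (H2, 10% Pd/C, EtOAc–MeOH, rt) gives 9.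

Further compounds
F1 | step 3 | (2S)-6,8-dibromo-5-hydroxy-7-methoxy-2-(4-methoxyphenyl)chroman-4-one | COc1c(Br)c(O)c2c(c1Br)O[C@H](c1ccc(OC)cc1)CC2=O
F2 | step 3 | (2S)-6,8-dibromo-5-hydroxy-2-(3-iodo-4-methoxyphenyl)-7-methoxychroman-4-one | COc1c(Br)c(O)c2c(c1Br)O[C@H](c1ccc(OC)c(I)c1)CC2=O
F3 | step 3 | 5-(benzyloxy)-2-[4-(benzyloxy)phenyl]-8-iodo-7-methoxy-4H-chromen-4-one | COc1cc(OCc2ccccc2)c2c(=O)cc(-c3ccc(OCc4ccccc4)cc3)oc2c1I
F4 | step 3 | 5-(benzyloxy)-2-[4-(benzyloxy)phenyl]-7-methoxy-8-(4,4,5,5-tetramethyl-1,3,2-dioxaborolan-2-yl)-4H-chromen-4-one | COc1cc(OCc2ccccc2)c2c(=O)cc(-c3ccc(OCc4ccccc4)cc3)oc2c1B1OC(C)(C)C(C)(C)O1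
F5 | step 4 | (2S)-2-{3-[5-(benzyloxy)-2-(4-(benzyloxy)phenyl)-7-methoxy-4-oxo-4H-chromen-8-yl]-4-hydroxyphenyl}-5-hydroxy-7-methoxychroman-4-one | COc1cc(O)c2c(c1)O[C@H](c1ccc(O)c(-c3c(OC)cc(OCc4ccccc4)c4c(=O)cc(-c5ccc(OCc6ccccc6)cc5)oc34)c1)CC2=O
F6 | step 4 | (2S)-2-{3-[5-(benzyloxy)-2-(4-(benzyloxy)phenyl)-7-methoxy-4-oxo-4H-chromen-8-yl]-4-methoxyphenyl}-5-hydroxy-7-methoxychroman-4-one | COc1cc(O)c2c(c1)O[C@H](c1ccc(OC)c(-c3c(OC)cc(OCc4ccccc4)c4c(=O)cc(-c5ccc(OCc6ccccc6)cc5)oc34)c1)CC2=O
F7 | step 5 | (2S)-6,8-dibromo-5-hydroxy-2-{3-[5-hydroxy-2-(4-hydroxyphenyl)-7-methoxy-4-oxo-4H-chromen-8-yl]-4-methoxyphenyl}-7-methoxychroman-4-one | COc1c(Br)c(O)c2c(c1Br)O[C@H](c1ccc(OC)c(-c3c(OC)cc(O)c4c(=O)cc(-c5ccc(O)cc5)oc34)c1)CC2=O
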